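**Strategy.** The biflavonoid is cut in the flavone pyranone (ring C): its C4 carbonyl lies between C4a of the phloroglucinol ring A and the aryloxy-bearing C3, so C4 is brought in as carbon monoxide. One Pd(dba)2-catalysed carbonylative acylation joins a symmetrical tris-MOM iodophloroglucinol, CO and the enolate of an α-aryloxy ketone, forming the C4a–C4 and C4–C3 bonds as an open 2-aryloxy-1,3-diketone. The ketone partner already carries the C2 aryl group (as its benzyl ether) and the diaryl ether to a masked benzaldehyde. Acid then closes ring C, and the unmasked aldehyde is elaborated into the (2S)-flavanone by Knoevenagel condensation and a thiourea-catalysed oxa-Michael cyclisation.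

Key step: step 5

Assumption: the quinidine-derived epi-amino thiourea is taken to deliver the (2S) series with this substrate; the sense must be checked on the first batch, and the quinine-derived pseudoenantiomer takes its place unchanged if it proves opposite.

**Step 1**
Reactants: 1 4-hydroxybenzaldehyde; 2 2-bromo-1-[4-(benzyloxy)phenyl]ethanone
Product: 3 4-{2-[4-(benzyloxy)phenyl]-2-oxoethoxy}benzaldehyde
Conditions: K2CO3, MeCN, 60 °C
Reagents that add atoms: none
Why: Williamson ether synthesis, the phenoxide displacing the activated phenacyl bromide by SN2, with a carbonate base too weak to drive aldol reaction of the product ketone with the aldehyde.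

**Step 2**
Reactants: 3 4-{2-[4-(benzyloxy)phenyl]-2-oxoethoxy}benzaldehyde
Product: 4 1-[4-(benzyloxy)phenyl]-2-[4-(1,3-dioxolan-2-yl)phenoxy]ethan-1-one
Conditions: TMSOCH2CH2OTMS, TMSOTf (cat.), CH2Cl2, −78 to −20 °C
Reagents that add atoms: 1,2-bis(trimethylsilyloxy)ethane, C[Si](C)(C)OCCO[Si](C)(C)C
Why: TMSOTf-catalysed acetalisation with the bis-silyl glycol ether converts the aldehyde chemoselectively at low temperature and leaves the conjugated aryl ketone; making the acetal after the ether bond avoids handling a labile para-hydroxybenzaldehyde acetal.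

**Step 3**
Reactants: 5 phloroglucinol
Product: 6 1,3,5-tris(methoxymethoxy)benzene
Conditions: NaH, MOMCl, DMF, 0 °C to rt
Reagents that add atoms: chloromethyl methyl ether, COCCl
Why: Threefold Williamson-type O-alkylation of the phenoxide by a hard alkoxymethyl electrophile (MOM protection).

**Step 4**
Reactants: 6 1,3,5-tris(methoxymethoxy)benzene
Product: 8 2-iodo-1,3,5-tris(methoxymethoxy)benzene, via 2,4,6-tris(methoxymethoxy)phenyllithium 7 (not isolated)
Conditions: n-BuLi, THF, 0 °C; then I2, −78 °C to rt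
Reagents that add atoms: iodine, II
Why: Directed ortho-metalation between two chelating OMOM groups followed by iodine quench; the three ring positions are equivalent, so only one mono-iodide can form.

**Step 5**
Reactants: 4 1-[4-(benzyloxy)phenyl]-2-[4-(1,3-dioxolan-2-yl)phenoxy]ethan-1-one; 8 2-iodo-1,3,5-tris(methoxymethoxy)benzene; 9 carbon monoxide
Product: 10 1-[4-(benzyloxy)phenyl]-2-[4-(1,3-dioxolan-2-yl)phenoxy]-3-[2,4,6-tris(methoxymethoxy)phenyl]propane-1,3-dione
Conditions: Pd(dba)2 (5 mol %), 1,3-bis(diphenylphosphino)propane (dppp, 6 mol %), NaN(SiMe3)2 (2.2 equiv), CO (1 atm), THF, 70 °C; then aq. NH4Cl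
Reagents that add atoms: none
Why: Zerovalent palladium from Pd(dba)2/dppp inserts into the C–I bond of 8, CO inserts to give an aroyl divalent palladium complex, and the sodium enolate of 4 displaces iodide and undergoes C–C reductive elimination, so that CO becomes C4 and the new bonds are C4a–C4 and C4–C3 of the later flavone. The closest known reaction type is the carbonylative α-arylation of aryl ketones with aryl iodides under Pd(dba)2 and a bidentate phosphine, which gives 1,3-diketones. No ring is closed and no stereocentre is controlled: the central CH(OAr) carbon is enolisable, forms as a racemate and becomes sp2 (C3) in step 6. Carbonylative C-acylation must win over direct α-arylation and O-acylation; the two ortho OMOM groups favour CO insertion at the crowded aryl–palladium bond over direct coupling, and the CO atmosphere with the chelating diphosphine keeps the aroyl complex intact until the enolate arrives. The ketone has a single enolisable CH2, acidified by the aryloxy group, and the iodide is symmetrical, so only one constitutional isomer can form. The more acidic diketone is held as its enolate by the second equivalent of base, which stops further acylation.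

**Step 6**
Reactants: 10 1-[4-(benzyloxy)phenyl]-2-[4-(1,3-dioxolan-2-yl)phenoxy]-3-[2,4,6-tris(methoxymethoxy)phenyl]propane-1,3-dione
Product: 12 4-({2-[4-(benzyloxy)phenyl]-5,7-dihydroxy-4-oxo-4H-chromen-3-yl}oxy)benzaldehyde, via 1-[4-(benzyloxy)phenyl]-2-(4-formylphenoxy)-3-(2,4,6-trihydroxyphenyl)propane-1,3-dione 11 (not isolated)
Conditions: 3 M aq. HCl, MeOH/THF, 60 °C
Reagents that add atoms: water, O
Why: Acid hydrolysis removes the three MOM acetals and the dioxolane, a freed ortho-phenol adds 6-exo-trig to the 4-benzyloxybenzoyl carbonyl and the hemiketal dehydrates to the γ-pyrone (the cyclodehydration stage of a Baker–Venkataraman flavone synthesis); the aryl benzyl ether is stable to dilute HCl.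

**Step 7**
Reactants: 12 4-({2-[4-(benzyloxy)phenyl]-5,7-dihydroxy-4-oxo-4H-chromen-3-yl}oxy)benzaldehyde
Product: 13 4-({7-(benzyloxy)-2-[4-(benzyloxy)phenyl]-5-hydroxy-4-oxo-4H-chromen-3-yl}oxy)benzaldehyde
Conditions: BnBr (1.05 equiv), K2CO3, DMF, rt
Reagents that add atoms: benzyl bromide, BrCc1ccccc1
Why: Williamson benzylation is selective for the acidic, unhindered 7-OH, because 5-OH is locked in a hydrogen bond to the C4 carbonyl; capping 7-OH keeps an acidic phenol away from the amine catalysts of steps 9 and 10.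

**Step 8**
Reactants: 14 1-[2,4-bis(benzyloxy)-6-hydroxyphenyl]ethanone
Product: 16 tert-butyl 3-[2,4-bis(benzyloxy)-6-hydroxyphenyl]-3-oxopropanoate, via dilithium phenoxide enolate 15 (not isolated)
Conditions: LiN(SiMe3)2 (3.2 equiv), THF, −78 to −20 °C; then Boc2O (1.05 equiv), −78 to 0 °C; aq. NH4Cl
Reagents that add atoms: di-tert-butyl dicarbonate, CC(C)(C)OC(=O)OC(=O)OC(C)(C)C
Why: Claisen-type C-acylation of a ketone enolate: in the dilithium dianion the enolate carbon is the most nucleophilic site, as in the C-aroylation of 2'-hydroxyacetophenone dianions, and the third equivalent of base stores the product as its enolate.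

**Step 9**
Reactants: 13 4-({7-(benzyloxy)-2-[4-(benzyloxy)phenyl]-5-hydroxy-4-oxo-4H-chromen-3-yl}oxy)benzaldehyde; 16 tert-butyl 3-[2,4-bis(benzyloxy)-6-hydroxyphenyl]-3-oxopropanoate
Product: 17 tert-butyl 2-[2,4-bis(benzyloxy)-6-hydroxybenzoyl]-3-[4-({7-(benzyloxy)-2-[4-(benzyloxy)phenyl]-5-hydroxy-4-oxo-4H-chromen-3-yl}oxy)phenyl]prop-2-enoate (either alkene geometry is acceptable)
Conditions: piperidine (cat.), AcOH (cat.), 4 Å MS, toluene, rt to 40 °C
Reagents that add atoms: none
Why: Knoevenagel condensation of the active methylene with the aryl aldehyde through the iminium ion, driven by water removal; the ketone-chelated phenol is a poor nucleophile under these buffered conditions, so the alkylidene should be isolable uncyclised.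

**Step 10**
Reactants: 17 tert-butyl 2-[2,4-bis(benzyloxy)-6-hydroxybenzoyl]-3-[4-({7-(benzyloxy)-2-[4-(benzyloxy)phenyl]-5-hydroxy-4-oxo-4H-chromen-3-yl}oxy)phenyl]prop-2-enoate
Product: 20 (2S)-5,7-bis(benzyloxy)-2-[4-({7-(benzyloxy)-2-[4-(benzyloxy)phenyl]-5-hydroxy-4-oxo-4H-chromen-3-yl}oxy)phenyl]-2,3-dihydro-4H-chromen-4-one, via tert-butyl (2S,3R)-4-oxochromane-3-carboxylate 18 (not isolated), via (2S,3R)-4-oxochromane-3-carboxylic acid 19 (not isolated)
Conditions: N-[3,5-bis(trifluoromethyl)phenyl]-N'-(9-deoxy-9-epi-quinidin-9-yl)thiourea (10 mol %), toluene, −25 °C; then TsOH·H2O, 80 °C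
Reagents that add atoms: none
Why: Bifunctional catalysis of a 6-endo-trig oxa-Michael addition, in which the thiourea binds the β-keto ester and the quinuclidine activates the phenol so that oxygen is delivered to one face of the alkylidene and sets C2 as (S) (C3 settles trans and is erased), after which TsOH cleaves the tert-butyl ester and the β-keto acid decarboxylates without touching C2.

**Step 11**
Reactants: 20 (2S)-5,7-bis(benzyloxy)-2-[4-({7-(benzyloxy)-2-[4-(benzyloxy)phenyl]-5-hydroxy-4-oxo-4H-chromen-3-yl}oxy)phenyl]-2,3-dihydro-4H-chromen-4-one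
Product: 21 (2S)-2-[4-({5,7-dihydroxy-2-(4-hydroxyphenyl)-4-oxo-4H-chromen-3-yl}oxy)phenyl]-5,7-dihydroxy-2,3-dihydro-4H-chromen-4-one (CNP0144321.1)
Conditions: H2 (1 atm), 10% Pd/C, EtOAc/MeOH, rt
Reagents that add atoms: none
Why: Catalytic hydrogenolysis cleaves the four aryl benzyl ethers under neutral conditions that neither enolise nor ring-open the flavanone, so C2 stays (S), and the tetrasubstituted flavone C2=C3 bond and both ketones should not be reduced at 1 atm and rt.

**Compound list**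
1 | 4-hydroxybenzaldehyde | O=Cc1ccc(O)cc1 | starting material
2 | 2-bromo-1-[4-(benzyloxy)phenyl]ethanone | O=C(CBr)c1ccc(OCc2ccccc2)cc1 | starting material
3 | 4-{2-[4-(benzyloxy)phenyl]-2-oxoethoxy}benzaldehyde | O=Cc1ccc(OCC(=O)c2ccc(OCc3ccccc3)cc2)cc1 | intermediate
4 | 1-[4-(benzyloxy)phenyl]-2-[4-(1,3-dioxolan-2-yl)phenoxy]ethan-1-one | O=C(COc1ccc(C2OCCO2)cc1)c1ccc(OCc2ccccc2)cc1 | intermediate
5 | phloroglucinol | Oc1cc(O)cc(O)c1 | starting material
6 | 1,3,5-tris(methoxymethoxy)benzene | COCOc1cc(OCOC)cc(OCOC)c1 | intermediate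
7 | 2,4,6-tris(methoxymethoxy)phenyllithium | [Li]c1c(OCOC)cc(OCOC)cc1OCOC | intermediate
8 | 2-iodo-1,3,5-tris(methoxymethoxy)benzene | COCOc1cc(OCOC)cc(OCOC)c1I | intermediate
9 | carbon monoxide | [C-]#[O+] | starting material
10 | 1-[4-(benzyloxy)phenyl]-2-[4-(1,3-dioxolan-2-yl)phenoxy]-3-[2,4,6-tris(methoxymethoxy)phenyl]propane-1,3-dione | O=C(c1ccc(OCc2ccccc2)cc1)C(Oc1ccc(C2OCCO2)cc1)C(=O)c1c(OCOC)cc(OCOC)cc1OCOC | intermediate
11 | 1-[4-(benzyloxy)phenyl]-2-(4-formylphenoxy)-3-(2,4,6-trihydroxyphenyl)propane-1,3-dione | O=Cc1ccc(OC(C(=O)c2ccc(OCc3ccccc3)cc2)C(=O)c2c(O)cc(O)cc2O)cc1 | intermediate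
12 | 4-({2-[4-(benzyloxy)phenyl]-5,7-dihydroxy-4-oxo-4H-chromen-3-yl}oxy)benzaldehyde | O=Cc1ccc(Oc2c(-c3ccc(OCc4ccccc4)cc3)oc3cc(O)cc(O)c3c2=O)cc1 | intermediate
13 | 4-({7-(benzyloxy)-2-[4-(benzyloxy)phenyl]-5-hydroxy-4-oxo-4H-chromen-3-yl}oxy)benzaldehyde | O=Cc1ccc(Oc2c(-c3ccc(OCc4ccccc4)cc3)oc3cc(OCc4ccccc4)cc(O)c3c2=O)cc1 | intermediate
14 | 1-[2,4-bis(benzyloxy)-6-hydroxyphenyl]ethanone | CC(=O)c1c(O)cc(OCc2ccccc2)cc1OCc1ccccc1 | starting material
15 | dilithium phenoxide enolate of 14 | [Li+].[Li+].C=C([O-])c1c([O-])cc(OCc2ccccc2)cc1OCc1ccccc1 | intermediate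
16 | tert-butyl 3-[2,4-bis(benzyloxy)-6-hydroxyphenyl]-3-oxopropanoate | CC(C)(C)OC(=O)CC(=O)c1c(O)cc(OCc2ccccc2)cc1OCc1ccccc1 | intermediate
17 | tert-butyl 2-[2,4-bis(benzyloxy)-6-hydroxybenzoyl]-3-[4-({7-(benzyloxy)-2-[4-(benzyloxy)phenyl]-5-hydroxy-4-oxo-4H-chromen-3-yl}oxy)phenyl]prop-2-enoate | CC(C)(C)OC(=O)C(=Cc1ccc(Oc2c(-c3ccc(OCc4ccccc4)cc3)oc3cc(OCc4ccccc4)cc(O)c3c2=O)cc1)C(=O)c1c(O)cc(OCc2ccccc2)cc1OCc1ccccc1 | intermediate
18 | tert-butyl (2S,3R)-5,7-bis(benzyloxy)-2-[4-({7-(benzyloxy)-2-[4-(benzyloxy)phenyl]-5-hydroxy-4-oxo-4H-chromen-3-yl}oxy)phenyl]-4-oxochromane-3-carboxylate | CC(C)(C)OC(=O)[C@@H]1[C@@H](c2ccc(Oc3c(-c4ccc(OCc5ccccc5)cc4)oc4cc(OCc5ccccc5)cc(O)c4c3=O)cc2)Oc2cc(OCc3ccccc3)cc(OCc3ccccc3)c2C1=O | intermediate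
19 | (2S,3R)-5,7-bis(benzyloxy)-2-[4-({7-(benzyloxy)-2-[4-(benzyloxy)phenyl]-5-hydroxy-4-oxo-4H-chromen-3-yl}oxy)phenyl]-4-oxochromane-3-carboxylic acid | OC(=O)[C@@H]1[C@@H](c2ccc(Oc3c(-c4ccc(OCc5ccccc5)cc4)oc4cc(OCc5ccccc5)cc(O)c4c3=O)cc2)Oc2cc(OCc3ccccc3)cc(OCc3ccccc3)c2C1=O | intermediate
20 | (2S)-5,7-bis(benzyloxy)-2-[4-({7-(benzyloxy)-2-[4-(benzyloxy)phenyl]-5-hydroxy-4-oxo-4H-chromen-3-yl}oxy)phenyl]-2,3-dihydro-4H-chromen-4-one | O=C1C[C@@H](c2ccc(Oc3c(-c4ccc(OCc5ccccc5)cc4)oc4cc(OCc5ccccc5)cc(O)c4c3=O)cc2)Oc2cc(OCc3ccccc3)cc(OCc3ccccc3)c21 | intermediate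
21 | (2S)-2-[4-({5,7-dihydroxy-2-(4-hydroxyphenyl)-4-oxo-4H-chromen-3-yl}oxy)phenyl]-5,7-dihydroxy-2,3-dihydro-4H-chromen-4-one | O=C1C[C@@H](c2ccc(Oc3c(-c4ccc(O)cc4)oc4cc(O)cc(O)c4c3=O)cc2)Oc2cc(O)cc(O)c21 | target

**Count.** Total steps: 11. Longest linear sequence: 8 steps (1, 2, 5, 6, 7, 9, 10, 11).

**Steps most likely to fail**

Step 5. Oxidative addition and CO insertion at the crowded, very electron-rich iodide may be slow, so that proto-deiodination, non-carbonylative α-arylation or enolate O-acylation takes over. The fallback sets out from 6 (with 4) and comes back at 10. Compound 6 is lithiated as in step 4 and the aryllithium 7 is quenched with DMF to give 2,4,6-tris(methoxymethoxy)benzaldehyde F1. The lithium enolate of 4 (LiN(i-Pr)2, THF, −78 °C) is added to F1 to give the aldol 1-[4-(benzyloxy)phenyl]-2-[4-(1,3-dioxolan-2-yl)phenoxy]-3-hydroxy-3-[2,4,6-tris(methoxymethoxy)phenyl]propan-1-one F2 as a diastereomer mixture. Dess–Martin periodinane (NaHCO3, CH2Cl2) then oxidises the secondary alcohol to diketone 10.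

Step 10. The di-ortho-substituted aroyl group may twist the acceptor out of the catalyst's preferred binding mode, giving poor facial selectivity or letting an uncatalysed racemic cyclisation compete. The fallback sets out from 17 and comes back at 20. Compound 17 is cyclised with catalytic Et3N in toluene at rt to the racemic trans tert-butyl 4-oxochromane-3-carboxylate F3. TsOH·H2O at 80 °C then gives, through the racemic 4-oxochromane-3-carboxylic acid F4, the racemic tetrabenzyl flavanone F5. Preparative chromatography on a chiral stationary phase (amylose tris(3,5-dimethylphenylcarbamate)) separates the enantiomers, and the (2S) enantiomer is 20.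

Step 8. Acylation at the phenoxide oxygen, or double acylation, may compete with C-acylation of the dianion. The fallback sets out from 14 and comes back at 16. The phenol is acylated on purpose (Boc2O, DMAP cat., CH2Cl2) to give 2-acetyl-3,5-bis(benzyloxy)phenyl tert-butyl carbonate F6. Enolisation with LiN(SiMe3)2 (2.2 equiv, THF, −78 to 0 °C) then triggers a Baker–Venkataraman-type O-to-C migration of the tert-butoxycarbonyl group through a six-membered tetrahedral intermediate that expels the phenoxide, delivering 16.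

**Further compounds**
F1 | step 5 | 2,4,6-tris(methoxymethoxy)benzaldehyde | O=Cc1c(OCOC)cc(OCOC)cc1OCOC
F2 | step 5 | 1-[4-(benzyloxy)phenyl]-2-[4-(1,3-dioxolan-2-yl)phenoxy]-3-hydroxy-3-[2,4,6-tris(methoxymethoxy)phenyl]propan-1-one (diastereomer mixture) | O=C(c1ccc(OCc2ccccc2)cc1)C(Oc1ccc(C2OCCO2)cc1)C(O)c1c(OCOC)cc(OCOC)cc1OCOC
F3 | step 10 | racemic trans tert-butyl 5,7-bis(benzyloxy)-2-[4-({7-(benzyloxy)-2-[4-(benzyloxy)phenyl]-5-hydroxy-4-oxo-4H-chromen-3-yl}oxy)phenyl]-4-oxochromane-3-carboxylate | CC(C)(C)OC(=O)C1C(c2ccc(Oc3c(-c4ccc(OCc5ccccc5)cc4)oc4cc(OCc5ccccc5)cc(O)c4c3=O)cc2)Oc2cc(OCc3ccccc3)cc(OCc3ccccc3)c2C1=O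
F4 | step 10 | racemic trans 5,7-bis(benzyloxy)-2-[4-({7-(benzyloxy)-2-[4-(benzyloxy)phenyl]-5-hydroxy-4-oxo-4H-chromen-3-yl}oxy)phenyl]-4-oxochromane-3-carboxylic acid | OC(=O)C1C(c2ccc(Oc3c(-c4ccc(OCc5ccccc5)cc4)oc4cc(OCc5ccccc5)cc(O)c4c3=O)cc2)Oc2cc(OCc3ccccc3)cc(OCc3ccccc3)c2C1=O
F5 | step 10 | racemic 5,7-bis(benzyloxy)-2-[4-({7-(benzyloxy)-2-[4-(benzyloxy)phenyl]-5-hydroxy-4-oxo-4H-chromen-3-yl}oxy)phenyl]-2,3-dihydro-4H-chromen-4-one | O=C1CC(c2ccc(Oc3c(-c4ccc(OCc5ccccc5)cc4)oc4cc(OCc5ccccc5)cc(O)c4c3=O)cc2)Oc2cc(OCc3ccccc3)cc(OCc3ccccc3)c21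
F6 | step 8 | 2-acetyl-3,5-bis(benzyloxy)phenyl tert-butyl carbonate | CC(=O)c1c(OC(=O)OC(C)(C)C)cc(OCc2ccccc2)cc1OCc1ccccc1
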